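(The earlier runs and the new flask stem from a simulated flask with constants of no real substance; the scatter is artificial.)

- Thursday's flask holds 0.10 M of substrate, 2.00 mM of free catalyst and 0.45 mM of impurity, which is a quarter of that catalyst. The four new flasks hold these amounts, while Saturday's flask holds more substrate, 0.15 M, so the reckoning below uses Thursday's run.

| flask | substrate | free catalyst | impurity | remark | time |
|---|---|---|---|---|---|
| Thursday's | 0.10 M | 2 mol% | 0.45 mM | run made earlier |  |
| Saturday's | 0.15 M | 2 mol% | 0.45 mM | run made earlier |  |
| green | 0.10 M | 2 mol% | 0.45 mM | a closed flask charged with all of it at once and left for 5.0 min | 5.0 min |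
| teal | 0.10 M | 2 mol% | 0.45 mM | one stirred flow tank at steady state, fed with the mixture as stated, mean residence time 5.0 min |  |
| ochre | 0.10 M (fed, over 2.50 min) | 2 mol% | 0.45 mM | all but substrate at the start; substrate goes in evenly over 2.50 min, the run ends at 5.0 min | 5.0 min |
| blue | 0.10 M | 2 mol% | 0.45 mM | a single well-mixed tank run continuously and read at steady state, 50.0 min in it on average |  |

- Thursday's (time / min: target / %, isomer of the product / %): 0.417: 19.3, 77.7; 1.00: 20.2, 78.6; 2.00: 20.6, 75.6; 5.00: 22.4, 74.4
- Saturday's (time / s: target / %, isomer of the product / %): 10.0: 11.0, 85.1; 15.0: 11.4, 86.3; 40.0: 14.2, 85.1; 90.0: 17.1, 82.0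

(each reading ± 1 percentage point)

- the stated concentrations are those of everything mixed, before any reaction; amounts are the same in each set-up
- what may be going on: substrate <-> target; target <-> isomer of the product; isomer of the product + free catalyst <-> substrate + free catalyst; target -> over-reaction product; free catalyst <-> dormant form; free catalyst + impurity -> spent catalyst
- the feed brings no volume worth counting
- the earlier runs were made in a closed, stirred flask
- the share counts what is present at the end, not what went on to other products

1. the set-up with the highest share of target in all that became target or isomer of the product, at the outlet or at the end ("none" if the first two lie within 2 percentage points) (green / teal / ochre / blue / none)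
2. share of target in all that became target or isomer of the product, at the outlet or at the end, green
3. share of target in all that became target or isomer of the product, at the outlet or at the end, teal
4. share of target in all that became target or isomer of the product, at the outlet or at the end, ochre
5. share of target in all that became target or isomer of the product, at the outlet or at the end, blue

- The share is target over target plus isomer of the product. On Thursday it reads 19.9%, 21.4% and 23.1% at 0.417 min, 2.00 min and 5.00 min.
- The share climbs 0.00958 min⁻¹ over the first stretch and 0.00576 min⁻¹ over the second, as a fraction, so the readings bend, within their scatter.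
- If the slope falls in step with the gap to a level, that fall gives the closing time T, the time in which the gap shrinks by a factor e: 4.24 min. Like the slopes, it is a reading and carries the scatter.
- The level, the thermodynamic end of kinetic against thermodynamic control, reads 24.7%. The early end, joined back to zero time, is 19.4%.
- My reckoning assumes the same early end and closing time in each flask. Green keeps a gap factor of exp(-t/T), t being its time, and a tank keeps 1/(1+τ/T), τ being its mean residence time. Ochre's factor is averaged over its dosing.
- This gives green 23.1%, teal 22.3%, ochre 22.5% and blue 24.3%. In this reckoning blue leads green by 1.2 percentage points, less than the margin.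
- The forecast, saying “the mixture relaxes slowly towards equilibrium”, gives green 23%, teal 22.5%, ochre 23.2%, blue 24.5% and the choice none.

    substrate ⇌ target (K = 23.0, k = 0.0536 s⁻¹)
    target ⇌ isomer of the product (K = 2.91, k = 0.00257 s⁻¹)
    isomer of the product + free catalyst ⇌ substrate + free catalyst, rate k3*[free catalyst]*[isomer of the product] forward; the back reaction follows from the equilibrium constant (k = 3.96 M⁻¹ s⁻¹)
    target → over-reaction product (k = 1.54 × 10⁻⁵ s⁻¹)
    free catalyst ⇌ dormant form (K = 2.27, k = 0.297 s⁻¹)
    free catalyst + impurity → spent catalyst (k = 7910 M⁻¹ s⁻¹)

- The flasks give green 24.3%, teal 27.0%, ochre 26.8% and blue 25.8%, so the choice is none. Teal, with c substrate at 0.00287 M, stands above green at 50.0 min, 25.5%. At that time the closing time leaves hardly any of green's gap, so 25.5% serves as the level. From it, the closing time puts green at 5.0 min at 23.6%, against 24.3%. By the closing time, blue keeps 7.82% of the gap, which gives 25.0%, and blue stands at 25.8%.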